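**Retrosynthetic overview**

- The target is opened at the exocyclic C3 methylene (decarboxylative Mannich methylenation of a C3 malonic-type acid) and at the C4 carboxyl, which is carried as a 4-methoxyphenyl ring and unmasked by oxidative ring degradation.
- Key disconnection C3–C4: rhodium carbene C–H insertion of the tert-butyl diazomalonate of an (R)-1-anisylalkan-2-ol. This step closes the only ring, the γ-lactone, and sets C4 (and C3).
- Feature used: in the ring O1–C2–C3–C4–C5, C3 lies between the C2 carbonyl and C4. A carbene on C3 of a malonate ester hung on the C5 oxygen is therefore 1,5-related to the C4–H bond, and after insertion C3 still carries the ester needed for the methylene group.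
- The diazomalonate comes from the (R)-carbinol, made from (S)-2-(4-methoxybenzyl)oxirane and a C12 Grignard reagent; the oxirane comes from (S)-epichlorohydrin and 4-methoxyphenylmagnesium bromide, so C5 is a purchased stereocentre.

Key step: step 9

Remark: ring atoms are called O1, C2 (carbonyl), C3, C4, C5 in all discussion, whatever the locants of the systematic names.

**Step 1**
Reactants: 1 (S)-epichlorohydrin; 2 4-methoxyphenylmagnesium bromide (THF solution)
Product: 3 (S)-1-chloro-3-(4-methoxyphenyl)propan-2-ol
Conditions: CuI (10 mol%), THF, −40 °C → −10 °C; then sat. aq. NH4Cl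
Reagents that add atoms: none
Why: Copper-catalysed Grignard opening of the epoxide at its unsubstituted carbon (SN2, faster than chloride displacement at low temperature) does not touch the C–O bond of the stereocentre, so the (S) centre of 1 is carried into 3 unchanged.

**Step 2**
Reactants: 3 (S)-1-chloro-3-(4-methoxyphenyl)propan-2-ol
Product: 4 (S)-2-(4-methoxybenzyl)oxirane
Conditions: NaOH (powdered), Et2O, rt
Reagents that add atoms: none
Why: Intramolecular Williamson etherification (3-exo-tet displacement of chloride by the alkoxide) closes the epoxide at the former CH2Cl carbon and leaves the stereocentre (S).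

**Step 3**
Reactants: 5 12-bromododecan-1-ol
Product: 6 (12-bromododecyloxy)(tert-butyl)dimethylsilane
Conditions: TBSCl, imidazole, CH2Cl2, 0 °C → rt
Reagents that add atoms: tert-butyldimethylsilyl chloride (TBSCl), CC(C)(C)[Si](C)(C)Cl
Why: Standard silylation of a primary alcohol gives an ether that tolerates Grignard formation and the later acylation.

**Step 4**
Reactants: 6 (12-bromododecyloxy)(tert-butyl)dimethylsilane; 4 (S)-2-(4-methoxybenzyl)oxirane
Product: 8 (R)-15-(tert-butyldimethylsilyloxy)-1-(4-methoxyphenyl)pentadecan-2-ol, via Grignard reagent 7 (not isolated)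
Conditions: Mg turnings (I2 cat.), THF, 45 °C; then CuI (10 mol%), 4, THF, −30 °C → 0 °C; then sat. aq. NH4Cl
Reagents that add atoms: none
Why: Grignard formation followed by copper-catalysed SN2 opening of the terminal epoxide at its CH2 carbon attaches the C12 chain without breaking the carbinol C–O bond, so the centre keeps its spatial arrangement and is named (R) only because the CIP priorities change.

**Step 5**
Reactants: 8 (R)-15-(tert-butyldimethylsilyloxy)-1-(4-methoxyphenyl)pentadecan-2-ol; 9 mono-tert-butyl malonate
Product: 10 tert-butyl (R)-15-(tert-butyldimethylsilyloxy)-1-(4-methoxyphenyl)pentadecan-2-yl malonate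
Conditions: DCC, DMAP (10 mol%), CH2Cl2, 0 °C → rt
Reagents that add atoms: none
Why: Steglich esterification acylates the secondary alcohol with the malonic half ester with retention, since the C–O bond of the stereocentre is not involved.

**Step 6**
Reactants: 10 tert-butyl (R)-15-(tert-butyldimethylsilyloxy)-1-(4-methoxyphenyl)pentadecan-2-yl malonate
Product: 11 tert-butyl (R)-15-hydroxy-1-(4-methoxyphenyl)pentadecan-2-yl malonate
Conditions: HF·pyridine, pyridine/THF, 0 °C → rt
Reagents that add atoms: none
Why: Fluoride-mediated desilylation under buffered conditions removes the primary TBS ether while the tert-butyl ester, the malonate and the anisyl group are inert.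

**Step 7**
Reactants: 11 tert-butyl (R)-15-hydroxy-1-(4-methoxyphenyl)pentadecan-2-yl malonate
Product: 12 tert-butyl (R)-15-acetoxy-1-(4-methoxyphenyl)pentadecan-2-yl malonate
Conditions: Ac2O, pyridine, DMAP (cat.), CH2Cl2, 0 °C → rt
Reagents that add atoms: acetic anhydride, CC(=O)OC(C)=O
Why: DMAP-catalysed O-acetylation of the primary alcohol installs the acetate of the target under conditions too weakly basic to C-acylate the malonate.

**Step 8**
Reactants: 12 tert-butyl (R)-15-acetoxy-1-(4-methoxyphenyl)pentadecan-2-yl malonate
Product: 13 tert-butyl (R)-15-acetoxy-1-(4-methoxyphenyl)pentadecan-2-yl 2-diazomalonate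
Conditions: p-ABSA, Et3N, MeCN, 0 °C → rt
Reagents that add atoms: 4-acetamidobenzenesulfonyl azide (p-ABSA), CC(=O)Nc1ccc(cc1)S(=O)(=O)N=[N+]=[N-]
Why: Regitz diazo transfer from the sulfonyl azide to the amine-generated malonate enolate gives the diazomalonate, and neither the acetate nor the tert-butyl ester reacts.

**Step 9**
Reactants: 13 tert-butyl (R)-15-acetoxy-1-(4-methoxyphenyl)pentadecan-2-yl 2-diazomalonate
Product: 14 tert-butyl (3S,4R,5R)-5-(13-acetoxytridecyl)-4-(4-methoxyphenyl)-2-oxotetrahydrofuran-3-carboxylate (all-trans)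
Conditions: Rh2(OAc)4 (2 mol%), CH2Cl2, reflux, slow addition of 13
Reagents that add atoms: none
Why: Rh2(OAc)4, a dimer of divalent rhodium, expels N2 from 13 to give an electrophilic rhodium carbene at C3, which inserts into the benzylic C4–H bond through a concerted three-centre transition state with hydride-transfer character and so forms the C3–C4 bond; the closest known reaction type is the dirhodium tetracarboxylate-catalysed intramolecular C–H insertion of 2-arylethyl α-alkoxycarbonyl-α-diazoacetates to trans 4-aryl-3-alkoxycarbonyl-γ-butyrolactones. The γ-lactone, the only ring, closes by 1,5-insertion along the chain C3–C2–O1–C5–C4. C4 is controlled by the existing C5 centre, because in the chair-like transition state the C5 chain and the anisyl group both sit pseudo-equatorial and end up trans on the ring. C3 is under thermodynamic control: as the methine between two carbonyls it epimerises readily and should settle trans to the aryl group, and it is removed again in step 12. The step needs site selectivity for C4–H over the equally 1,5-related C6–H2 of the chain, over C5–H (β-lactone), over the primary C–H bonds of the tert-butyl group and over addition to the arene. The p-methoxy group, which stabilises the positive charge building at C4, the five-membered transition state and the low reactivity of primary C–H bonds should secure this, but it remains the main risk of the route.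

**Step 10**
Reactants: 14 tert-butyl (3S,4R,5R)-5-(13-acetoxytridecyl)-4-(4-methoxyphenyl)-2-oxotetrahydrofuran-3-carboxylate
Product: 15 (2R,3S,4S)-2-(13-acetoxytridecyl)-4-(tert-butoxycarbonyl)-5-oxotetrahydrofuran-3-carboxylic acid
Conditions: RuCl3·xH2O (5 mol%), NaIO4 (ca. 15 equiv), EtOAc/MeCN/H2O, rt
Reagents that add atoms: sodium periodate, [Na+].[O-]I(=O)(=O)=O; water, O
Why: Catalytic RuO4, generated from RuCl3 and NaIO4, degrades the electron-rich anisyl ring to a carboxylic acid on the carbon that carried it (the known use of an aryl group as a latent carboxyl), and since no bond to C4 is broken its configuration is kept while the esters, the lactone and the saturated chain are inert.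

**Step 11**
Reactants: 15 (2R,3S,4S)-2-(13-acetoxytridecyl)-4-(tert-butoxycarbonyl)-5-oxotetrahydrofuran-3-carboxylic acid
Product: 16 (2R,3S,4R)-2-(13-acetoxytridecyl)-5-oxotetrahydrofuran-3,4-dicarboxylic acid
Conditions: TFA/CH2Cl2 (1:3), 0 °C → rt; evaporate, use crude
Reagents that add atoms: none
Why: Acidolysis of the tert-butyl ester (E1 loss of isobutene) frees the C3 acid while the acetate, the lactone and the C4 acid are stable to anhydrous acid, and the malonic-type diacid is taken on crude to avoid premature decarboxylation.

**Step 12**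
Reactants: 16 (2R,3S,4R)-2-(13-acetoxytridecyl)-5-oxotetrahydrofuran-3,4-dicarboxylic acid
Product: 18 (2R,3S)-2-(13-acetoxytridecyl)-4-methylene-5-oxotetrahydrofuran-3-carboxylic acid, via Mannich base 17 (not isolated)
Conditions: 37% aq. HCHO, Et2NH, NaOAc, AcOH, rt → 70 °C
Reagents that add atoms: formaldehyde, C=O
Why: Mannich reaction of the C3 malonic half acid with the iminium ion from formaldehyde and diethylamine, followed by decarboxylative elimination of the amine, gives the exocyclic methylene (the standard decarboxylative methylenation of α-carboxy lactones), which removes the C3 centre and leaves C4 and C5 untouched in the buffered acidic medium.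

**Compound list**

1 | (S)-epichlorohydrin | ClC[C@@H]1CO1 | starting material
2 | 4-methoxyphenylmagnesium bromide (THF solution) | COc1ccc([Mg]Br)cc1 | starting material
3 | (S)-1-chloro-3-(4-methoxyphenyl)propan-2-ol | ClC[C@@H](O)Cc1ccc(OC)cc1 | intermediate
4 | (S)-2-(4-methoxybenzyl)oxirane | C1[C@@H](O1)Cc2ccc(OC)cc2 | intermediate
5 | 12-bromododecan-1-ol | OCCCCCCCCCCCCBr | starting material
6 | (12-bromododecyloxy)(tert-butyl)dimethylsilane | CC(C)(C)[Si](C)(C)OCCCCCCCCCCCCBr | intermediate
7 | 12-(tert-butyldimethylsilyloxy)dodecylmagnesium bromide (formed in the flask) | CC(C)(C)[Si](C)(C)OCCCCCCCCCCCC[Mg]Br | intermediate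
8 | (R)-15-(tert-butyldimethylsilyloxy)-1-(4-methoxyphenyl)pentadecan-2-ol | CC(C)(C)[Si](C)(C)OCCCCCCCCCCCCC[C@@H](O)Cc1ccc(OC)cc1 | intermediate
9 | mono-tert-butyl malonate | OC(=O)CC(=O)OC(C)(C)C | starting material
10 | tert-butyl (R)-15-(tert-butyldimethylsilyloxy)-1-(4-methoxyphenyl)pentadecan-2-yl malonate | CC(C)(C)OC(=O)CC(=O)O[C@H](CCCCCCCCCCCCCO[Si](C)(C)C(C)(C)C)Cc1ccc(OC)cc1 | intermediate
11 | tert-butyl (R)-15-hydroxy-1-(4-methoxyphenyl)pentadecan-2-yl malonate | CC(C)(C)OC(=O)CC(=O)O[C@H](CCCCCCCCCCCCCO)Cc1ccc(OC)cc1 | intermediate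
12 | tert-butyl (R)-15-acetoxy-1-(4-methoxyphenyl)pentadecan-2-yl malonate | CC(C)(C)OC(=O)CC(=O)O[C@H](CCCCCCCCCCCCCOC(C)=O)Cc1ccc(OC)cc1 | intermediate
13 | tert-butyl (R)-15-acetoxy-1-(4-methoxyphenyl)pentadecan-2-yl 2-diazomalonate | CC(C)(C)OC(=O)C(=[N+]=[N-])C(=O)O[C@H](CCCCCCCCCCCCCOC(C)=O)Cc1ccc(OC)cc1 | intermediate
14 | tert-butyl (3S,4R,5R)-5-(13-acetoxytridecyl)-4-(4-methoxyphenyl)-2-oxotetrahydrofuran-3-carboxylate (all-trans) | CC(C)(C)OC(=O)[C@@H]1C(=O)O[C@H](CCCCCCCCCCCCCOC(C)=O)[C@H]1c2ccc(OC)cc2 | intermediate
15 | (2R,3S,4S)-2-(13-acetoxytridecyl)-4-(tert-butoxycarbonyl)-5-oxotetrahydrofuran-3-carboxylic acid | CC(C)(C)OC(=O)[C@@H]1C(=O)O[C@H](CCCCCCCCCCCCCOC(C)=O)[C@H]1C(=O)O | intermediate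
16 | (2R,3S,4R)-2-(13-acetoxytridecyl)-5-oxotetrahydrofuran-3,4-dicarboxylic acid | OC(=O)[C@@H]1C(=O)O[C@H](CCCCCCCCCCCCCOC(C)=O)[C@H]1C(=O)O | intermediate
17 | (2R,3S,4R)-2-(13-acetoxytridecyl)-4-(diethylaminomethyl)-5-oxotetrahydrofuran-3,4-dicarboxylic acid (formed in the flask; aminomethyl group expected anti to the neighbouring carboxyl) | CCN(CC)C[C@]1(C(=O)O)C(=O)O[C@H](CCCCCCCCCCCCCOC(C)=O)[C@H]1C(=O)O | intermediate
18 | (2R,3S)-2-(13-acetoxytridecyl)-4-methylene-5-oxotetrahydrofuran-3-carboxylic acid | C=C1C(=O)O[C@H](CCCCCCCCCCCCCOC(C)=O)[C@H]1C(=O)O | target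

**Step count**

Total: 12 steps. Longest linear sequence: 11 steps (steps 1, 2 and 4–12, from 1 to 18).

**Steps most likely to fail**

Step 9. The carbene may insert into the wrong C–H bond (C6–H2 of the chain or C5–H), add to the anisyl ring, or give a mixture at C4 relative to C5. The fallback sets out from 8 and comes back at 14. It replaces the acceptor/acceptor malonate carbene by an acceptor-only acetate carbene on a dirhodium carboxamidate, a catalyst class known to direct diazoacetates of 2-arylethanols into the benzylic C–H bond, and introduces the C3 carboxyl only after the ring exists. Alcohol 8 is acylated with bromoacetyl bromide (pyridine, CH2Cl2, 0 °C) to the bromoacetate F1. N,N'-Ditosylhydrazine and DBU (THF, 0 °C) convert this into the diazoacetate F2. Slow addition of F2 to Rh2(NHCOCH3)4 (dirhodium tetraacetamidate) in refluxing CH2Cl2 should close the trans 4-anisyl lactone F3. The lactone enolate (LiN(SiMe3)2, 2.2 equiv, THF, −78 °C) is C-acylated with Boc2O anti to the aryl group to give the tert-butyl ester F4; this is done while the chain still carries the silyl ether, so no acetate is exposed to strong base. HF·pyridine then gives the alcohol F5, and Ac2O/pyridine returns 14.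

Step 10. Degradation of the arene may stall at partly oxidised ring fragments, or oxidation may spread to the C3 methine between the two carbonyls. The fallback sets out from 14 and comes back at 15. The ring is cleaved by ozone instead of a metal oxo species: exhaustive ozonolysis (O3, CH2Cl2/AcOH, −20 °C) followed by oxidative work-up (30% H2O2, HCO2H, rt → 40 °C). This is a known metal-free way to turn an electron-rich aryl group into a carboxylic acid; it attacks only the π system and leaves C–H bonds alone. No compound outside the compound list is made (F0).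

Step 12. The crude diacid 16 may decarboxylate before the iminium ion captures C3, giving the lactone without the methylene group, or the liberated amine may add to the product. The fallback sets out from 15 and comes back at 18. The C–C bond is made before the acid is unmasked, with a preformed iminium salt: 15 is treated with dimethylmethyleneammonium iodide and Et3N (CH2Cl2, rt) to give the tert-butyl ester Mannich base F6, alkylated at C3 anti to the C4 carboxyl. TFA/CH2Cl2 removes the tert-butyl group to give the amino diacid F7, and warming in NaOAc/AcOH (60 °C) should bring about decarboxylative loss of dimethylamine to 18.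

**Further compounds**

F1 | step 9 | (R)-15-(tert-butyldimethylsilyloxy)-1-(4-methoxyphenyl)pentadecan-2-yl 2-bromoacetate | BrCC(=O)O[C@H](CCCCCCCCCCCCCO[Si](C)(C)C(C)(C)C)Cc1ccc(OC)cc1
F2 | step 9 | (R)-15-(tert-butyldimethylsilyloxy)-1-(4-methoxyphenyl)pentadecan-2-yl 2-diazoacetate | [N-]=[N+]=CC(=O)O[C@H](CCCCCCCCCCCCCO[Si](C)(C)C(C)(C)C)Cc1ccc(OC)cc1
F3 | step 9 | (4R,5R)-5-[13-(tert-butyldimethylsilyloxy)tridecyl]-4-(4-methoxyphenyl)dihydrofuran-2(3H)-one | O=C1O[C@H](CCCCCCCCCCCCCO[Si](C)(C)C(C)(C)C)[C@@H](c2ccc(OC)cc2)C1
F4 | step 9 | tert-butyl (3S,4R,5R)-5-[13-(tert-butyldimethylsilyloxy)tridecyl]-4-(4-methoxyphenyl)-2-oxotetrahydrofuran-3-carboxylate | CC(C)(C)OC(=O)[C@@H]1C(=O)O[C@H](CCCCCCCCCCCCCO[Si](C)(C)C(C)(C)C)[C@H]1c2ccc(OC)cc2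
F5 | step 9 | tert-butyl (3S,4R,5R)-5-(13-hydroxytridecyl)-4-(4-methoxyphenyl)-2-oxotetrahydrofuran-3-carboxylate | CC(C)(C)OC(=O)[C@@H]1C(=O)O[C@H](CCCCCCCCCCCCCO)[C@H]1c2ccc(OC)cc2
F0 | step 10 | none | none
F6 | step 12 | (2R,3S,4S)-2-(13-acetoxytridecyl)-4-(tert-butoxycarbonyl)-4-(dimethylaminomethyl)-5-oxotetrahydrofuran-3-carboxylic acid | CN(C)C[C@]1(C(=O)OC(C)(C)C)C(=O)O[C@H](CCCCCCCCCCCCCOC(C)=O)[C@H]1C(=O)O
F7 | step 12 | (2R,3S,4R)-2-(13-acetoxytridecyl)-4-(dimethylaminomethyl)-5-oxotetrahydrofuran-3,4-dicarboxylic acid | CN(C)C[C@]1(C(=O)O)C(=O)O[C@H](CCCCCCCCCCCCCOC(C)=O)[C@H]1C(=O)O
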